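## The problem

The target 24 is a flavonol: rings A and C form a chromen-4-one fused through C4a–C8a, ring B (3′,5′-dihydroxy-4′-methoxyphenyl) sits on C2, C3 bears a hydroxyl, and ring A carries oxygen on every carbon except C6 (5-OH, 7-OH, 8-OMe, O1 on C8a). There is no stereocentre, so nothing has to be controlled in three dimensions and the difficulty is entirely regiochemical. Two of the oxygens are methyl ethers (C8 and C4′) and five are free hydroxyls, so the hydroxyl protecting group must come off without touching a methyl ether, and the ring A methoxy group must end up on C8 and not on C6. The pyranone opens with hard nucleophiles at C2, a free 5-hydroxy-8-methoxyflavone can isomerise to its 6-methoxy isomer in hot strong acid (Wessely–Moser rearrangement), and the free polyphenol is oxidised by air in base; the phenols should therefore stay masked until a final neutral step. The ring fusion puts O1 (on C8a) and the acyl carbon C4 (on C4a) on neighbouring ring A carbons, and C4a has the C5 oxygen on its other side. An oxygen/acyl pair next to an alkoxy group is what a carboxylic acid delivers to a 3-alkoxyaryne, and if the acid is an arylpropiolic acid, C3, C2 and ring B come with it. The C8 and C3 oxygens are then left for later, and both sit on positions that established flavone chemistry can address selectively.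

## Retrosynthesis

**24 ⇒ 23.** The four O–benzyl bonds at O5, O7, O3′ and O5′ are cut last. Benzyl is preferred to methyl, which could not be told apart from the two native methyl ethers, and to acetal groups, whose acidic removal would invite Wessely–Moser isomerisation. Flavonol 23 is no simpler in skeleton, but its benzyl ethers are what allow fluoride, methoxide and LiN(iPr)2 to be used upstream. The forward step must cleave benzyl ethers without reducing the C2=C3 bond or the carbonyl.

**23 ⇒ 20.** The C3–O bond is cut. C3 originates from an alkyne carbon in the ring-forming step and so arrives as C–H. C3–H is the ring proton next to the carbonyl and the one that LiN(iPr)2 should remove. Flavone 20 lacks one oxygen. The forward step must metalate C3 without attacking C4 or opening ring C.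

**20 ⇒ 19 ⇒ 18.** The C8–OMe bond is cut to the C8 bromide 19, and the C8–Br bond to the C8–H flavone 18. The C8 oxygen is deliberately kept out of the aryne, where a second flanking alkoxy group would cancel the polarisation that sets the regiochemistry. Electrophilic halogenation of 5,7-dialkoxyflavones goes to C8, and copper-mediated methoxylation of the bromide is established. The forward steps must choose C8 over C6 and over the ring B positions C2′/C6′.

**18 ⇒ 8 + 15.** Three bonds are cut at once: O1–C8a, C4–C4a and O1–C2. This removes ring C and gives the ortho-silylaryl triflate 8 and the arylpropiolic acid 15. The neighbouring cuts (aldol/oxidative cyclisation of a chalcone, or acylation of a preformed ortho-hydroxyacetophenone) each form fewer bonds and need a ring A ketone made beforehand. Here ring A enters as the aryne 16, and the acid supplies O1, C4, C3, C2 and ring B. The forward reaction must add the carboxylate oxygen to the aryne carbon remote from the benzyloxy group, shift the acyl group to the neighbouring carbon to give the ynone 17, and close by 6-endo attack of the phenoxide.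

**8 ⇒ 7 ⇒ 6 ⇒ 2 ⇒ 1.** The O–S bond of the triflate is cut to phenol 7, the carbamate is restored (6), the C–Si bond is cut to carbamate 2, and the carbamate C–O bond to phenol 1. Phenol 1 is symmetrical, so the two positions ortho to the carbamate in 2 are identical and each is flanked by a benzyloxy group; carbamate-directed lithiation therefore has a single outcome. The only other ring position, between the two ethers, is activated by the weaker directing groups alone. The forward sequence asks for ring lithiation next to the carbamate in preference to that site and to benzylic lithiation.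

**15 ⇒ 14 ⇒ 13 ⇒ 12 ⇒ 11 ⇒ 10 ⇒ 9.** The C–CO2H bond is cut to acetylide 14, the alkyne is traced to dibromoalkene 13 and aldehyde 12, and the aldehyde through alcohol 11 and ester 10 to acid 9. Acid 9 already has the 4-methoxy group between two free phenols, so no selective methylation is needed. All steps are standard functional-group changes on a symmetrical ring.

## Roads not taken

**Alternative 1:** The cut is through C2–C3 and C3–O, with no ring closure. Rh2(OAc)4 would decompose the ring A diazoketone 1-[4,6-bis(benzyloxy)-3-methoxy-2-(methoxymethoxy)phenyl]-2-diazoethan-1-one A2. Benzyl alcohol A3 would add to the carbenoid, and the resulting ylide or enol would be trapped by aldehyde 12, activated with Ti(OiPr)4. The product would be the racemic aldol 2-(benzyloxy)-1-[4,6-bis(benzyloxy)-3-methoxy-2-(methoxymethoxy)phenyl]-3-[3,5-bis(benzyloxy)-4-methoxyphenyl]-3-hydroxypropan-1-one A1.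
- Merits: in A1 the C3 oxygen is installed in the bond-forming event and the C8 methoxy group is carried from the start, so neither late C–H functionalisation of the chosen plan is needed. In these two respects it is the better road.
- Weak points: ring C is still open in A1, so oxidation of the C2 carbinol, removal of the acetal and cyclodehydration must follow, and the two stereocentres of A1 are made only to be erased. A2 derives from a benzoic acid with four differently substituted oxygens, which is a long synthesis in itself. The doubly ortho-substituted aroyl carbenoid from A2 is prone to Wolff rearrangement, and simple O–H insertion of A3 without aldehyde capture is the usual competitor.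
- Comparison: the chosen plan closes the ring and forms three skeletal bonds in one step from a symmetrical ring A precursor three steps from a commercial phenol. Its price is two regiochemical operations after ring closure.

**Alternative 2:** The cut is O1–C8a alone. The precursor is 2-(benzyloxy)-1-[4-(benzyloxy)-2-hydroxy-5-methoxyphenyl]-3-[3,5-bis(benzyloxy)-4-methoxyphenyl]propane-1,3-dione A5, whose ring A has hydrogen at the future C8a. Anodic oxidation of this para-methoxyphenol in a buffered methanolic electrolyte would give the quinone monoketal 5-(benzyloxy)-2-{2-(benzyloxy)-3-[3,5-bis(benzyloxy)-4-methoxyphenyl]-3-oxopropanoyl}-4,4-dimethoxycyclohexa-2,5-dien-1-one A6. With the current off, the enol oxygen of A6 would add to C8a, and loss of methanol would rearomatise the ring to 3,7-bis(benzyloxy)-2-[3,5-bis(benzyloxy)-4-methoxyphenyl]-5-hydroxy-8-methoxychromen-4-one A4.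
- Merits: the native C8 methoxy group is the control element, the C3 and C8 oxygens are in place, and only hydrogenolysis separates A4 from 24. Its end game is three steps shorter than that of the chosen plan, and no bromination or lithiation is needed.
- Weak points: A5 contains an enolised α-alkoxy-1,3-diketone and a trialkoxyphenyl ring B, both oxidisable near the potential required for the phenol. In A6 the solvent has two other conjugate positions open to it. The cascade has no close precedent on a substrate this crowded, and A5 itself needs an acyl-transfer sequence with a benzyloxyacetyl unit.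
- Comparison: the chosen plan has a longer tail but a key step that belongs to a defined, precedented reaction class, and it needs no electrochemical equipment.

**Alternative 3:** The cuts are C4a–C4, C4–C3 and O1–C2. 3,5-Bis(benzyloxy)-2-iodo-6-methoxyphenol A8, carbon monoxide A10 and 1,3-bis(benzyloxy)-5-ethynyl-2-methoxybenzene A9 would combine under PdCl2(PPh3)2 in an amine solvent. This carbonylative alkynylation and cyclisation would give 5,7-bis(benzyloxy)-2-[3,5-bis(benzyloxy)-4-methoxyphenyl]-8-methoxychromen-4-one A7, which is identical with compound 20.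
- Merits: the reaction type is at least as well established as the aryne insertion. A9 is one step shorter than acid 15, since no carboxylation is needed, and A7 already carries the C8 methoxy group, so steps 10 and 11 of the chosen route would vanish. On step count after ring formation this road is better.
- Weak points: the difficulty moves into A8, a benzene with five substituents and four differentiated oxygens. Its last step, iodination of a phenol with two free positions, faces the same ortho/para ambiguity that the chosen plan faces at C8 versus C6, and without the precedent that exists for flavones. The doubly ortho-substituted iodide A8 is slow in oxidative addition. When uptake of A10 lags, direct coupling of A8 with A9 without carbonyl insertion competes, and 5-exo closure to aurones is a known side path.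
- Comparison: the chosen plan makes its regiochemical decision on the flavone, where C8 selectivity is documented, and its ring A precursor comes from a symmetrical phenol. It pays with two extra late steps.

Key step: step 9

Assumption: 3,5-bis(benzyloxy)phenol (1) and 3,5-dihydroxy-4-methoxybenzoic acid (9) are taken as purchasable, and benzyl is the only protecting group so that a single neutral hydrogenolysis ends the route.

## Route

Step 1
Reactants: 1 3,5-bis(benzyloxy)phenol
Product: 2 3,5-bis(benzyloxy)phenyl N-isopropylcarbamate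
Conditions: iPrNCO, Et3N (cat.), CH2Cl2, rt
Reagents that add atoms: isopropyl isocyanate, CC(C)N=C=O
Why: Base-catalysed addition of a phenol to an isocyanate (carbamoylation); the secondary carbamate becomes a strong ortho-directing group after N-silylation and can later be removed under mild amine conditions.

Step 2
Reactants: 2 3,5-bis(benzyloxy)phenyl N-isopropylcarbamate
Product: 6 3,5-bis(benzyloxy)-2-(trimethylsilyl)phenyl N-isopropylcarbamate, via N-silyl carbamate 3 (not isolated), via aryllithium 4 (not isolated), via bis-silyl carbamate 5 (not isolated)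
Conditions: TBSOTf, TMEDA, Et2O, 0 °C to rt; n-BuLi, TMEDA, −78 °C; TMSCl, −78 °C to rt; aq. NaHSO4
Reagents that add atoms: chlorotrimethylsilane, C[Si](C)(C)Cl
Why: Directed ortho-metalation: after N-silylation in the flask, the carbamate (the strongest directing group present) and the adjacent benzyloxy group cooperate, so n-BuLi/TMEDA at −78 °C should remove the ring proton between them (both such positions are equivalent by symmetry) faster than the proton between the two ethers or a benzylic proton. TMSCl traps the aryllithium and the N-silyl group is hydrolysed in the acidic work-up.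

Step 3
Reactants: 6 3,5-bis(benzyloxy)-2-(trimethylsilyl)phenyl N-isopropylcarbamate
Product: 8 3,5-bis(benzyloxy)-2-(trimethylsilyl)phenyl trifluoromethanesulfonate, via silylphenol 7 (not isolated)
Conditions: Et2NH, DBU, MeCN, 40 °C; then PhNTf2, rt
Reagents that add atoms: N-phenylbis(trifluoromethanesulfonimide), O=S(=O)(N(c1ccccc1)S(=O)(=O)C(F)(F)F)C(F)(F)F
Why: E1cB cleavage of the N-monosubstituted carbamate by DBU, with Et2NH scavenging the isocyanate as a urea, frees the hindered phenoxide, which is O-triflated in the same flask; this is the usual close of the carbamate route to ortho-silylaryl triflates.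

Step 4
Reactants: 9 3,5-dihydroxy-4-methoxybenzoic acid
Product: 10 benzyl 3,5-bis(benzyloxy)-4-methoxybenzoate
Conditions: BnBr, K2CO3, DMF, 60 °C
Reagents that add atoms: benzyl bromide, BrCc1ccccc1
Why: Williamson alkylation (SN2) of both phenoxides and the carboxylate in one operation; the methyl ether is untouched.

Step 5
Reactants: 10 benzyl 3,5-bis(benzyloxy)-4-methoxybenzoate
Product: 11 [3,5-bis(benzyloxy)-4-methoxyphenyl]methanol
Conditions: LiAlH4, THF, 0 °C to rt
Reagents that add atoms: none
Why: Hydride reduction of an ester to the primary alcohol; benzyl aryl ethers are inert and the benzyl alcohol released from the ester is removed by chromatography.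

Step 6
Reactants: 11 [3,5-bis(benzyloxy)-4-methoxyphenyl]methanol
Product: 12 3,5-bis(benzyloxy)-4-methoxybenzaldehyde
Conditions: MnO2, CH2Cl2, rt
Reagents that add atoms: none
Why: MnO2 oxidises benzylic alcohols selectively to aldehydes without over-oxidation to the acid.

Step 7
Reactants: 12 3,5-bis(benzyloxy)-4-methoxybenzaldehyde
Product: 13 1,3-bis(benzyloxy)-5-(2,2-dibromoethenyl)-2-methoxybenzene
Conditions: CBr4, PPh3, CH2Cl2, 0 °C
Reagents that add atoms: carbon tetrabromide, BrC(Br)(Br)Br
Why: First stage of the Corey–Fuchs homologation, a Wittig-type olefination by the ylide formed from PPh3 and CBr4; aromatic aldehydes are the standard substrates.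

Step 8
Reactants: 13 1,3-bis(benzyloxy)-5-(2,2-dibromoethenyl)-2-methoxybenzene
Product: 15 3-[3,5-bis(benzyloxy)-4-methoxyphenyl]prop-2-ynoic acid, via lithium acetylide 14 (not isolated)
Conditions: n-BuLi (2.2 equiv), THF, −78 °C; CO2; aq. HCl, 0 °C
Reagents that add atoms: carbon dioxide, O=C=O
Why: Second stage of the Corey–Fuchs homologation: bromine–lithium exchange and Fritsch–Buttenberg–Wiechell rearrangement give the lithium acetylide, which is carboxylated by CO2. Cold acidification and isolation without heating should avoid decarboxylation.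

Step 9
Reactants: 8 3,5-bis(benzyloxy)-2-(trimethylsilyl)phenyl trifluoromethanesulfonate; 15 3-[3,5-bis(benzyloxy)-4-methoxyphenyl]prop-2-ynoic acid
Product: 18 5,7-bis(benzyloxy)-2-[3,5-bis(benzyloxy)-4-methoxyphenyl]chromen-4-one, via aryne 16 (not isolated), via hydroxyaryl ynone 17 (not isolated)
Conditions: CsF (excess), THF, 125 °C (sealed tube); 8 in excess over 15
Reagents that add atoms: none
Why: CsF converts acid 15 into its caesium carboxylate and, by attack of fluoride on silicon with loss of triflate, releases aryne 16 from 8. The carboxylate oxygen adds to the aryne carbon remote from the benzyloxy group (the future C8a), because the inductively withdrawing ether distorts the triple bond and stabilises the aryl anion developing on the carbon next to it (the future C4a). This anion attacks the adjacent ester carbonyl (4-exo-trig) and the four-membered alkoxide opens with C–O cleavage; this anionic ortho-acyl shift amounts to insertion of the aryne into the acid C–O bond, forms O1–C8a and C4–C4a, and gives the phenoxide of ynone 17. The phenoxide then adds to the β-carbon of the ynone, closing ring C by 6-endo-dig oxa-Michael addition (O1–C2), and protonation at C3 gives 18. The closest known reaction type is the fluoride-induced insertion of arynes into the C–O bond of carboxylic acids to give ortho-hydroxyaryl ketones, which with alkynoic acids continues to chromones and flavones. No stereocentre is formed. Three selectivities are needed: the sense of addition to the aryne, secured by the single flanking alkoxy group with the other neighbour (the future C8) left as hydrogen; acyl shift over protonation to the aryl ester, favoured by the hot aprotic medium; and 6-endo over 5-exo-dig closure to an aurone, favoured for a phenoxide adding to a carbonyl-polarised ynone in an aprotic solvent.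

Step 10
Reactants: 18 5,7-bis(benzyloxy)-2-[3,5-bis(benzyloxy)-4-methoxyphenyl]chromen-4-one
Product: 19 5,7-bis(benzyloxy)-2-[3,5-bis(benzyloxy)-4-methoxyphenyl]-8-bromochromen-4-one
Conditions: NBS (1.05 equiv), DMF, 0 °C to rt, dark
Reagents that add atoms: N-bromosuccinimide, O=C1CCC(=O)N1Br
Why: Electrophilic aromatic bromination; in fully O-alkylated 5,7-dioxygenated flavones the established site is C8 (ortho to O1 and to the C7 ether, para to the C5 ether), and ring A is more activated than ring B, which is conjugated to the electron-poor pyranone. One equivalent of NBS in DMF in the dark avoids radical benzylic bromination.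

Step 11
Reactants: 19 5,7-bis(benzyloxy)-2-[3,5-bis(benzyloxy)-4-methoxyphenyl]-8-bromochromen-4-one
Product: 20 5,7-bis(benzyloxy)-2-[3,5-bis(benzyloxy)-4-methoxyphenyl]-8-methoxychromen-4-one
Conditions: NaOMe, CuBr, MeOH/DMF, 110 °C
Reagents that add atoms: sodium methoxide, C[O-].[Na+]
Why: Copper-mediated Ullmann-type methoxylation of an aryl bromide, the standard way to convert 8-bromoflavones into 8-methoxyflavones; benzyl and methyl aryl ethers are inert to methoxide.

Step 12
Reactants: 20 5,7-bis(benzyloxy)-2-[3,5-bis(benzyloxy)-4-methoxyphenyl]-8-methoxychromen-4-one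
Product: 23 5,7-bis(benzyloxy)-2-[3,5-bis(benzyloxy)-4-methoxyphenyl]-3-hydroxy-8-methoxychromen-4-one, via 3-lithioflavone 21 (not isolated), via 3-boronate 22 (not isolated)
Conditions: LiN(iPr)2, THF, −78 °C; B(OMe)3; AcOH, 30% H2O2, 0 °C to rt
Reagents that add atoms: hydrogen peroxide, OO
Why: C3–H, next to the carbonyl, is the most acidic ring proton of a flavone and is removed by LiN(iPr)2 at −78 °C (carbonyl-directed vinylic lithiation). Borylation with B(OMe)3 and oxidative 1,2-migration with H2O2 turn C–Li into C–OH; this lithiation–borylation–oxidation sequence is the known conversion of flavones into flavonols.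

Step 13
Reactants: 23 5,7-bis(benzyloxy)-2-[3,5-bis(benzyloxy)-4-methoxyphenyl]-3-hydroxy-8-methoxychromen-4-one
Product: 24 2-(3,5-dihydroxy-4-methoxyphenyl)-3,5,7-trihydroxy-8-methoxychromen-4-one
Conditions: H2 (1 atm), Pd/C, THF/MeOH, rt
Reagents that add atoms: none
Why: Catalytic hydrogenolysis cleaves the four benzyl aryl ethers under neutral conditions and leaves the methyl ethers, the tetrasubstituted enolic C2=C3 bond and the vinylogous-ester carbonyl intact; neutrality avoids acid-induced Wessely–Moser isomerisation of the 5-hydroxy-8-methoxy pattern.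

## Compound list

1 | 3,5-bis(benzyloxy)phenol | Oc1cc(OCc2ccccc2)cc(OCc2ccccc2)c1 | starting material
2 | 3,5-bis(benzyloxy)phenyl N-isopropylcarbamate | CC(C)NC(=O)Oc1cc(OCc2ccccc2)cc(OCc2ccccc2)c1 | intermediate
3 | 3,5-bis(benzyloxy)phenyl N-(tert-butyldimethylsilyl)-N-isopropylcarbamate | CC(C)N(C(=O)Oc1cc(OCc2ccccc2)cc(OCc2ccccc2)c1)[Si](C)(C)C(C)(C)C | intermediate
4 | 2-lithio derivative of 3 (lithium on the ring carbon between the carbamate and a benzyloxy group) | [Li]c1c(OC(=O)N(C(C)C)[Si](C)(C)C(C)(C)C)cc(OCc2ccccc2)cc1OCc1ccccc1 | intermediate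
5 | 3,5-bis(benzyloxy)-2-(trimethylsilyl)phenyl N-(tert-butyldimethylsilyl)-N-isopropylcarbamate | CC(C)N(C(=O)Oc1cc(OCc2ccccc2)cc(OCc2ccccc2)c1[Si](C)(C)C)[Si](C)(C)C(C)(C)C | intermediate
6 | 3,5-bis(benzyloxy)-2-(trimethylsilyl)phenyl N-isopropylcarbamate | CC(C)NC(=O)Oc1cc(OCc2ccccc2)cc(OCc2ccccc2)c1[Si](C)(C)C | intermediate
7 | 3,5-bis(benzyloxy)-2-(trimethylsilyl)phenol | C[Si](C)(C)c1c(O)cc(OCc2ccccc2)cc1OCc1ccccc1 | intermediate
8 | 3,5-bis(benzyloxy)-2-(trimethylsilyl)phenyl trifluoromethanesulfonate | C[Si](C)(C)c1c(OS(=O)(=O)C(F)(F)F)cc(OCc2ccccc2)cc1OCc1ccccc1 | intermediate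
9 | 3,5-dihydroxy-4-methoxybenzoic acid | COc1c(O)cc(C(=O)O)cc1O | starting material
10 | benzyl 3,5-bis(benzyloxy)-4-methoxybenzoate | COc1c(OCc2ccccc2)cc(C(=O)OCc2ccccc2)cc1OCc1ccccc1 | intermediate
11 | [3,5-bis(benzyloxy)-4-methoxyphenyl]methanol | COc1c(OCc2ccccc2)cc(CO)cc1OCc1ccccc1 | intermediate
12 | 3,5-bis(benzyloxy)-4-methoxybenzaldehyde | COc1c(OCc2ccccc2)cc(C=O)cc1OCc1ccccc1 | intermediate
13 | 1,3-bis(benzyloxy)-5-(2,2-dibromoethenyl)-2-methoxybenzene | COc1c(OCc2ccccc2)cc(C=C(Br)Br)cc1OCc1ccccc1 | intermediate
14 | lithium [3,5-bis(benzyloxy)-4-methoxyphenyl]acetylide | [Li]C#Cc1cc(OCc2ccccc2)c(OC)c(OCc2ccccc2)c1 | intermediate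
15 | 3-[3,5-bis(benzyloxy)-4-methoxyphenyl]prop-2-ynoic acid | OC(=O)C#Cc1cc(OCc2ccccc2)c(OC)c(OCc2ccccc2)c1 | intermediate
16 | 3,5-bis(benzyloxy)benzyne (1,2-didehydro-3,5-bis(benzyloxy)benzene) | C1#CC(OCc2ccccc2)=CC(OCc2ccccc2)=C1 | intermediate
17 | 1-[2,4-bis(benzyloxy)-6-hydroxyphenyl]-3-[3,5-bis(benzyloxy)-4-methoxyphenyl]prop-2-yn-1-one (present as its caesium phenoxide) | O=C(C#Cc1cc(OCc2ccccc2)c(OC)c(OCc2ccccc2)c1)c1c(O)cc(OCc2ccccc2)cc1OCc1ccccc1 | intermediate
18 | 5,7-bis(benzyloxy)-2-[3,5-bis(benzyloxy)-4-methoxyphenyl]chromen-4-one | O=c1cc(-c2cc(OCc3ccccc3)c(OC)c(OCc3ccccc3)c2)oc2cc(OCc3ccccc3)cc(OCc3ccccc3)c12 | intermediate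
19 | 5,7-bis(benzyloxy)-2-[3,5-bis(benzyloxy)-4-methoxyphenyl]-8-bromochromen-4-one | O=c1cc(-c2cc(OCc3ccccc3)c(OC)c(OCc3ccccc3)c2)oc2c(Br)c(OCc3ccccc3)cc(OCc3ccccc3)c12 | intermediate
20 | 5,7-bis(benzyloxy)-2-[3,5-bis(benzyloxy)-4-methoxyphenyl]-8-methoxychromen-4-one | COc1c(OCc2ccccc2)cc(OCc2ccccc2)c2c1oc(-c1cc(OCc3ccccc3)c(OC)c(OCc3ccccc3)c1)cc2=O | intermediate
21 | 3-lithio derivative of 20 | [Li]c1c(-c2cc(OCc3ccccc3)c(OC)c(OCc3ccccc3)c2)oc2c(OC)c(OCc3ccccc3)cc(OCc3ccccc3)c2c1=O | intermediate
22 | dimethyl {5,7-bis(benzyloxy)-2-[3,5-bis(benzyloxy)-4-methoxyphenyl]-8-methoxy-4-oxochromen-3-yl}boronate | COB(OC)c1c(-c2cc(OCc3ccccc3)c(OC)c(OCc3ccccc3)c2)oc2c(OC)c(OCc3ccccc3)cc(OCc3ccccc3)c2c1=O | intermediate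
23 | 5,7-bis(benzyloxy)-2-[3,5-bis(benzyloxy)-4-methoxyphenyl]-3-hydroxy-8-methoxychromen-4-one | COc1c(OCc2ccccc2)cc(OCc2ccccc2)c2c1oc(-c1cc(OCc3ccccc3)c(OC)c(OCc3ccccc3)c1)c(O)c2=O | intermediate
24 | 2-(3,5-dihydroxy-4-methoxyphenyl)-3,5,7-trihydroxy-8-methoxychromen-4-one (no stereocentres) | COc1c(O)cc(-c2oc3c(OC)c(O)cc(O)c3c(=O)c2O)cc1O | target

## Step count and risk

Total: 13 steps. Longest linear sequence: 10 steps (steps 4–8, 9, 10–13). The ring A arm (steps 1–3) joins at step 9.

**Step 9 (key step).** Three things may go wrong: protonation of the aryl anion before the acyl shift, so that the sequence stops at O-arylation; loss of CO2 from the electron-rich caesium arylpropiolate at 125 °C before it meets the aryne; and closure of the phenoxide in the 5-exo mode. The fallback sets out from aldehyde 12 and returns at flavone 18. Claisen–Schmidt condensation of 12 with purchased 1-[2,4-bis(benzyloxy)-6-hydroxyphenyl]ethan-1-one F1 (KOH, EtOH, rt) should give (E)-1-[2,4-bis(benzyloxy)-6-hydroxyphenyl]-3-[3,5-bis(benzyloxy)-4-methoxyphenyl]prop-2-en-1-one F2. Catalytic I2 in DMSO at 120 °C should then close ring C by oxa-Michael addition and dehydrogenation to 18.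

**Step 2.** n-BuLi may deprotonate a benzylic CH2 of the aryl benzyl ethers, followed by 1,2-Wittig shift; lithiation may occur between the two ethers instead of next to the carbamate; or both carbamate-ortho positions may be silylated. The fallback sets out from phenol 1 and returns at triflate 8, replacing deprotonation by halogen–metal exchange. Bromination with NBS (CH2Cl2, −78 °C) should give 3,5-bis(benzyloxy)-2-bromophenol F3, to be separated from its 4-bromo isomer. O-Silylation with HMDS gives [3,5-bis(benzyloxy)-2-bromophenoxy]trimethylsilane F4. n-BuLi in THF at −100 °C effects bromine–lithium exchange, which is much faster than benzylic deprotonation, and 1,3 O-to-C silyl migration (retro-Brook) to lithium 3,5-bis(benzyloxy)-2-(trimethylsilyl)phenoxide F5, the salt of 7. Tf2O then gives 8.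

**Step 10.** Bromination may occur at C6 or at C2′ of ring B, or twice. The fallback sets out from 18 and returns at 20, placing the oxygen para to a phenoxide instead of going through a halide. MgBr2·OEt2 removes the chelated C5 benzyl group selectively to give 7-(benzyloxy)-2-[3,5-bis(benzyloxy)-4-methoxyphenyl]-5-hydroxychromen-4-one F6. Elbs persulfate oxidation (K2S2O8, aq. KOH/pyridine) attacks C8, para to the phenoxide, giving potassium 7-(benzyloxy)-2-[3,5-bis(benzyloxy)-4-methoxyphenyl]-5-hydroxy-4-oxochromen-8-yl sulfate F7. Mild acid hydrolysis gives 7-(benzyloxy)-2-[3,5-bis(benzyloxy)-4-methoxyphenyl]-5,8-dihydroxychromen-4-one F8. MeI/K2CO3 in acetone methylates the non-chelated C8 hydroxyl to 7-(benzyloxy)-2-[3,5-bis(benzyloxy)-4-methoxyphenyl]-5-hydroxy-8-methoxychromen-4-one F9, and BnBr/K2CO3 in hot DMF re-benzylates O5 to give 20.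

**Step 11.** Reductive loss of bromine at the doubly ortho-substituted C8, or methoxide attack at C2 with opening of the pyranone, may compete with C–O coupling. The fallback sets out from 19 and returns at 20. Miyaura borylation (B2pin2, Pd(dppf)Cl2, KOAc, dioxane, 90 °C) should give 5,7-bis(benzyloxy)-2-[3,5-bis(benzyloxy)-4-methoxyphenyl]-8-(4,4,5,5-tetramethyl-1,3,2-dioxaborolan-2-yl)chromen-4-one F10. Oxidation with NaBO3 in THF/water gives 5,7-bis(benzyloxy)-2-[3,5-bis(benzyloxy)-4-methoxyphenyl]-8-hydroxychromen-4-one F11, and MeI/K2CO3 in DMF gives 20.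

**Step 12.** Metalation at C3 may be incomplete, the 3-lithio species may fragment by ring opening, or the amide may add to the carbonyl. The fallback sets out from 20 and returns at 23 without an organometallic. Dimethyldioxirane in acetone/CH2Cl2 at 0 °C should epoxidise C2=C3 to racemic 5,7-bis(benzyloxy)-2-[3,5-bis(benzyloxy)-4-methoxyphenyl]-2,3-epoxy-8-methoxy-2,3-dihydrochromen-4-one F12, necessarily cis-fused. A trace of p-TsOH opens the epoxide at C2 and tautomerises it to 23. Exposure must be short, because the oxidant also attacks benzylic C–H bonds slowly.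

## Further compounds

F1 | step 9 | 1-[2,4-bis(benzyloxy)-6-hydroxyphenyl]ethan-1-one (purchased) | CC(=O)c1c(O)cc(OCc2ccccc2)cc1OCc1ccccc1
F2 | step 9 | (E)-1-[2,4-bis(benzyloxy)-6-hydroxyphenyl]-3-[3,5-bis(benzyloxy)-4-methoxyphenyl]prop-2-en-1-one | COc1c(OCc2ccccc2)cc(/C=C/C(=O)c2c(O)cc(OCc3ccccc3)cc2OCc2ccccc2)cc1OCc1ccccc1
F3 | step 2 | 3,5-bis(benzyloxy)-2-bromophenol | Oc1cc(OCc2ccccc2)cc(OCc2ccccc2)c1Br
F4 | step 2 | [3,5-bis(benzyloxy)-2-bromophenoxy]trimethylsilane | C[Si](C)(C)Oc1cc(OCc2ccccc2)cc(OCc2ccccc2)c1Br
F5 | step 2 | lithium 3,5-bis(benzyloxy)-2-(trimethylsilyl)phenoxide | [Li+].[O-]c1cc(OCc2ccccc2)cc(OCc2ccccc2)c1[Si](C)(C)C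
F6 | step 10 | 7-(benzyloxy)-2-[3,5-bis(benzyloxy)-4-methoxyphenyl]-5-hydroxychromen-4-one | O=c1cc(-c2cc(OCc3ccccc3)c(OC)c(OCc3ccccc3)c2)oc2cc(OCc3ccccc3)cc(O)c12
F7 | step 10 | potassium 7-(benzyloxy)-2-[3,5-bis(benzyloxy)-4-methoxyphenyl]-5-hydroxy-4-oxochromen-8-yl sulfate | O=c1cc(-c2cc(OCc3ccccc3)c(OC)c(OCc3ccccc3)c2)oc2c(OS(=O)(=O)[O-])c(OCc3ccccc3)cc(O)c12.[K+]
F8 | step 10 | 7-(benzyloxy)-2-[3,5-bis(benzyloxy)-4-methoxyphenyl]-5,8-dihydroxychromen-4-one | O=c1cc(-c2cc(OCc3ccccc3)c(OC)c(OCc3ccccc3)c2)oc2c(O)c(OCc3ccccc3)cc(O)c12
F9 | step 10 | 7-(benzyloxy)-2-[3,5-bis(benzyloxy)-4-methoxyphenyl]-5-hydroxy-8-methoxychromen-4-one | COc1c(OCc2ccccc2)cc(O)c2c1oc(-c1cc(OCc3ccccc3)c(OC)c(OCc3ccccc3)c1)cc2=O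
F10 | step 11 | 5,7-bis(benzyloxy)-2-[3,5-bis(benzyloxy)-4-methoxyphenyl]-8-(4,4,5,5-tetramethyl-1,3,2-dioxaborolan-2-yl)chromen-4-one | CC1(C)OB(OC1(C)C)c1c(OCc2ccccc2)cc(OCc2ccccc2)c2c1oc(-c1cc(OCc3ccccc3)c(OC)c(OCc3ccccc3)c1)cc2=O
F11 | step 11 | 5,7-bis(benzyloxy)-2-[3,5-bis(benzyloxy)-4-methoxyphenyl]-8-hydroxychromen-4-one | Oc1c(OCc2ccccc2)cc(OCc2ccccc2)c2c1oc(-c1cc(OCc3ccccc3)c(OC)c(OCc3ccccc3)c1)cc2=O
F12 | step 12 | 5,7-bis(benzyloxy)-2-[3,5-bis(benzyloxy)-4-methoxyphenyl]-2,3-epoxy-8-methoxy-2,3-dihydrochromen-4-one (racemic, cis-fused, one enantiomer drawn) | O=C1[C@H]2O[C@@]2(c2cc(OCc3ccccc3)c(OC)c(OCc3ccccc3)c2)Oc2c(OC)c(OCc3ccccc3)cc(OCc3ccccc3)c12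
A1 | alternative 1 | 2-(benzyloxy)-1-[4,6-bis(benzyloxy)-3-methoxy-2-(methoxymethoxy)phenyl]-3-[3,5-bis(benzyloxy)-4-methoxyphenyl]-3-hydroxypropan-1-one (racemic, one diastereomer drawn) | COCOc1c(OC)c(OCc2ccccc2)cc(OCc2ccccc2)c1C(=O)[C@H](OCc1ccccc1)[C@@H](O)c1cc(OCc2ccccc2)c(OC)c(OCc2ccccc2)c1
A2 | alternative 1 | 1-[4,6-bis(benzyloxy)-3-methoxy-2-(methoxymethoxy)phenyl]-2-diazoethan-1-one | COCOc1c(OC)c(OCc2ccccc2)cc(OCc2ccccc2)c1C(=O)C=[N+]=[N-]
A3 | alternative 1 | benzyl alcohol | OCc1ccccc1
A4 | alternative 2 | 3,7-bis(benzyloxy)-2-[3,5-bis(benzyloxy)-4-methoxyphenyl]-5-hydroxy-8-methoxychromen-4-one | COc1c(OCc2ccccc2)cc(O)c2c1oc(-c1cc(OCc3ccccc3)c(OC)c(OCc3ccccc3)c1)c(OCc1ccccc1)c2=O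
A5 | alternative 2 | 2-(benzyloxy)-1-[4-(benzyloxy)-2-hydroxy-5-methoxyphenyl]-3-[3,5-bis(benzyloxy)-4-methoxyphenyl]propane-1,3-dione (racemic, enolisable) | COc1cc(C(=O)C(OCc2ccccc2)C(=O)c2cc(OCc3ccccc3)c(OC)c(OCc3ccccc3)c2)c(O)cc1OCc1ccccc1
A6 | alternative 2 | 5-(benzyloxy)-2-{2-(benzyloxy)-3-[3,5-bis(benzyloxy)-4-methoxyphenyl]-3-oxopropanoyl}-4,4-dimethoxycyclohexa-2,5-dien-1-one | COC1(OC)C=C(C(=O)C(OCc2ccccc2)C(=O)c2cc(OCc3ccccc3)c(OC)c(OCc3ccccc3)c2)C(=O)C=C1OCc1ccccc1
A7 | alternative 3 | 5,7-bis(benzyloxy)-2-[3,5-bis(benzyloxy)-4-methoxyphenyl]-8-methoxychromen-4-one | COc1c(OCc2ccccc2)cc(OCc2ccccc2)c2c1oc(-c1cc(OCc3ccccc3)c(OC)c(OCc3ccccc3)c1)cc2=O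
A8 | alternative 3 | 3,5-bis(benzyloxy)-2-iodo-6-methoxyphenol | COc1c(O)c(I)c(OCc2ccccc2)cc1OCc1ccccc1
A9 | alternative 3 | 1,3-bis(benzyloxy)-5-ethynyl-2-methoxybenzene | C#Cc1cc(OCc2ccccc2)c(OC)c(OCc2ccccc2)c1
A10 | alternative 3 | carbon monoxide | [C-]#[O+]
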